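**Retrosynthetic overview**
- Last C–C bond: the C10=C11 alkylidene, by aldol condensation of a 2-deoxy-D-ribose-derived γ-lactone (C11–C15 and C20, carrying C12 and C13) with a C1–C10 aldehyde; desilylation ends the route.
- Key disconnection C5–C6: a one-pot union of the C1–C5 pinacol boronate (2Z alkene and angelate already in place), the C6–C10 (S)-propargylic alcohol and MeMgBr, which also makes the C7–CH3 bond and the 6E alkene.
- Enabling feature: the C8 hydroxyl, 1,3 to C6. As its magnesium alkoxide it directs anti-methylmagnesiation of the C6≡C7 alkyne and holds the metal on C6 cis to C8 in a temporary five-membered O8–Mg–C6=C7–C8 ring (a 2,5-dihydro-1,2-oxamagnesole, not in the target). The invertive boron-to-carbon 1,2-shift, with extrusion of boron, then places C5 trans to C8.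
- C8 is set by Noyori transfer hydrogenation of a silyl ynone; C12 and C13 come from the chiral pool; 2Z comes from commercial (Z)-3-methylpent-2-en-4-yn-1-ol.
- Ring order: the γ-lactone is taken intact from the sugar lactone and never built; the only ring formed is the temporary oxamagnesole, made and destroyed in the key step.

Key step: step 8

Remark: locants follow the acyclic diterpenoid chain (C1 = CH2–O-angelate … C15 = isopropylidene carbon, lactone carbonyl = C20); read this way the target is 2Z,6E,8S,10E,12S,13R with a (Z)-2-methylbut-2-enoate (angelate) at O1, and compounds 1, 2, 7 and 18 are assumed to be commercial.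

**Step 1**
Reactants: 1 (Z)-3-methylpent-2-en-4-yn-1-ol; 2 angelic acid [(Z)-2-methylbut-2-enoic acid]
Product: 4 (Z)-3-methylpent-2-en-4-yn-1-yl (Z)-2-methylbut-2-enoate, via mixed anhydride 3 (not isolated)
Conditions: 2, 2,4,6-trichlorobenzoyl chloride, Et3N, toluene, rt; then 1, 80 °C
Reagents that add atoms: none
Why: Yamaguchi-type esterification through mixed anhydride 3, run without a nucleophilic amine catalyst, should acylate the primary allylic alcohol without isomerising the (Z)-angeloyl group to the tigloyl isomer.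

**Step 2**
Reactants: 4 (Z)-3-methylpent-2-en-4-yn-1-yl (Z)-2-methylbut-2-enoate
Product: 5 (Z)-3-methylpenta-2,4-dien-1-yl (Z)-2-methylbut-2-enoate
Conditions: H2 (1 atm), Pd/CaCO3 poisoned with Pb(OAc)2, quinoline, EtOAc, rt
Reagents that add atoms: none
Why: Lindlar semi-hydrogenation of the terminal alkyne stops at the vinyl stage and leaves the trisubstituted 2Z alkene and the angelate double bond untouched.

**Step 3**
Reactants: 5 (Z)-3-methylpenta-2,4-dien-1-yl (Z)-2-methylbut-2-enoate
Product: 6 (Z)-3-methyl-5-(4,4,5,5-tetramethyl-1,3,2-dioxaborolan-2-yl)pent-2-en-1-yl (Z)-2-methylbut-2-enoate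
Conditions: HBpin, [Ir(cod)Cl]2 (cat.), dppm (cat.), CH2Cl2, rt
Reagents that add atoms: pinacolborane, [H]B1OC(C)(C)C(C)(C)O1
Why: Iridium-catalysed anti-Markovnikov 1,2-hydroboration of the unsubstituted vinyl terminus of a 1,3-diene with pinacolborane, a known route to homoallylic boronates, should place boron on C5 and leave the trisubstituted alkenes and the ester untouched.

**Step 4**
Reactants: 7 methyl 3,3-dimethoxypropanoate
Product: 8 3,3-dimethoxy-N-methoxy-N-methylpropanamide
Conditions: MeNH(OMe)·HCl, i-PrMgCl, THF, −20 °C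
Reagents that add atoms: N,O-dimethylhydroxylamine hydrochloride, CNOC.Cl
Why: Weinreb amide formation by aminolysis of the methyl ester with the magnesium amide of N,O-dimethylhydroxylamine is standard and tolerates the dimethyl acetal.

**Step 5**
Reactants: 8 3,3-dimethoxy-N-methoxy-N-methylpropanamide
Product: 9 5,5-dimethoxy-1-(trimethylsilyl)pent-1-yn-3-one
Conditions: Me3SiC≡CH, n-BuLi, THF, −78 °C; then 8, −78 → 0 °C; aq. NH4Cl
Reagents that add atoms: trimethylsilylacetylene, C#C[Si](C)(C)C
Why: Weinreb ketone synthesis, in which the lithium acetylide adds only once because the chelated tetrahedral intermediate survives until aqueous work-up.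

**Step 6**
Reactants: 9 5,5-dimethoxy-1-(trimethylsilyl)pent-1-yn-3-one
Product: 10 (S)-5,5-dimethoxy-1-(trimethylsilyl)pent-1-yn-3-ol
Conditions: Ru[(S,S)-TsDPEN](p-cymene) (cat.), i-PrOH, rt
Reagents that add atoms: none
Why: Noyori asymmetric transfer hydrogenation of an alkynyl ketone, in which the (S,S)-TsDPEN ruthenium hydride distinguishes the alkynyl from the sp3 flank and should deliver the (S)-propargylic alcohol, the future C8 stereocentre.

**Step 7**
Reactants: 10 (S)-5,5-dimethoxy-1-(trimethylsilyl)pent-1-yn-3-ol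
Product: 11 (S)-5,5-dimethoxypent-1-yn-3-ol
Conditions: K2CO3, MeOH, rt
Reagents that add atoms: none
Why: Carbonate-catalysed methanolysis of the alkynyl C–Si bond (protodesilylation) frees the terminal alkyne without touching the acetal or the carbinol centre.

**Step 8**
Reactants: 11 (S)-5,5-dimethoxypent-1-yn-3-ol; 6 (Z)-3-methyl-5-(4,4,5,5-tetramethyl-1,3,2-dioxaborolan-2-yl)pent-2-en-1-yl (Z)-2-methylbut-2-enoate
Product: 15 (2Z,6E,8S)-8-hydroxy-10,10-dimethoxy-3,7-dimethyldeca-2,6-dien-1-yl (Z)-2-methylbut-2-enoate, via oxamagnesole 12 (not isolated), via boron ate complex 13 (not isolated), via iodoboronate 14 (not isolated)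
Conditions: 11 (1.5 equiv), MeMgBr (2.9 equiv), CuI (15 mol%), THF, −20 °C → rt; then 6 (1.0 equiv), −78 → 0 °C; I2, THF, −78 °C; NaOMe, MeOH, −78 → −20 °C
Reagents that add atoms: methylmagnesium bromide, C[Mg]Br
Why: Proposed new method: the magnesium alkoxide of 11 undergoes copper-catalysed anti-methylmagnesiation of its terminal alkyne (a known reaction of propargylic alcohols), which puts CH3 on C7 and holds Mg on C6 cis to C8 in the five-membered chelate 12; this alkenyl group is then transferred to the boron atom of 6 to give ate complex 13, iodine triggers the 1,2-shift of the primary alkyl group from boron to C6 anti to the iodonium bridge (the new C5–C6 bond, 14), and methoxide-induced anti elimination of boron and iodide releases 15. The closest known reaction type is the Zweifel olefination of alkyl pinacol boronates with alkenyl Grignard reagents; new here are the generation of the alkenylmagnesium in the same flask by carbomagnesiation and the presence of the γ-magnesium alkoxide during iodination. The only ring closed is the temporary oxamagnesole ring of 12, formed by O8-to-Mg chelation during the anti addition across C6≡C7 and opened again when boron is expelled; no ring of the target is formed. No new stereocentre arises: the 6E geometry follows from two stereospecific anti events on an alkenyl metal whose geometry is fixed by the chelate ring (metal cis to C8, hence C5 trans to C8), and the C8 configuration from step 6 is not touched. The step needs regioselective methyl delivery to C7, secured by the alkoxide chelate, and chemoselective attack on boron in the presence of the angelate, secured by MeMgBr being the limiting reagent (no free methyl Grignard when 6 is added), by fast complexation of the boronate at −78 °C and by the hindered, conjugated ester; the tertiary C7–I centre of 14 disfavours epoxide formation by the neighbouring alkoxide.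

**Step 9**
Reactants: 15 (2Z,6E,8S)-8-hydroxy-10,10-dimethoxy-3,7-dimethyldeca-2,6-dien-1-yl (Z)-2-methylbut-2-enoate
Product: 16 (2Z,6E,8S)-8-acetoxy-10,10-dimethoxy-3,7-dimethyldeca-2,6-dien-1-yl (Z)-2-methylbut-2-enoate
Conditions: Ac2O, pyridine, CH2Cl2, rt
Reagents that add atoms: acetic anhydride, CC(=O)OC(C)=O
Why: Standard acetylation of the secondary allylic alcohol installs the C8 acetate with retention, the acetal and the angelate being inert.

**Step 10**
Reactants: 16 (2Z,6E,8S)-8-acetoxy-10,10-dimethoxy-3,7-dimethyldeca-2,6-dien-1-yl (Z)-2-methylbut-2-enoate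
Product: 17 (2Z,6E,8S)-8-acetoxy-3,7-dimethyl-10-oxodeca-2,6-dien-1-yl (Z)-2-methylbut-2-enoate
Conditions: LiBF4, MeCN/H2O (98:2), rt
Reagents that add atoms: water, O
Why: Mild Lewis-acid-promoted hydrolysis of the dimethyl acetal in wet acetonitrile should unveil the C10 aldehyde without ionising the allylic acetate or eliminating acetic acid.

**Step 11**
Reactants: 18 2-deoxy-D-ribose
Product: 19 2-deoxy-D-ribono-1,4-lactone [(4S,5R)-4-hydroxy-5-(hydroxymethyl)dihydrofuran-2(3H)-one]
Conditions: Br2, H2O, rt
Reagents that add atoms: none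
Why: Bromine-water oxidation of the aldose hemiacetal is the classical route to the 1,4-lactone and leaves both carbinol stereocentres of the chiral pool (future C12 and C13) untouched.

**Step 12**
Reactants: 19 2-deoxy-D-ribono-1,4-lactone
Product: 20 (4S,5R)-4-[(tert-butyldimethylsilyl)oxy]-5-{[(tert-butyldimethylsilyl)oxy]methyl}dihydrofuran-2(3H)-one
Conditions: TBSCl, imidazole, DMF, rt
Reagents that add atoms: tert-butyldimethylsilyl chloride, CC(C)(C)[Si](C)(C)Cl
Why: Silylation of both hydroxyl groups with TBSCl and imidazole is routine for this diol.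

**Step 13**
Reactants: 20 (4S,5R)-4-[(tert-butyldimethylsilyl)oxy]-5-{[(tert-butyldimethylsilyl)oxy]methyl}dihydrofuran-2(3H)-one
Product: 21 (4S,5R)-4-[(tert-butyldimethylsilyl)oxy]-5-(hydroxymethyl)dihydrofuran-2(3H)-one
Conditions: TFA/H2O/THF (1:1:4), 0 °C
Reagents that add atoms: none
Why: Acid-catalysed hydrolysis discriminates sterically between the primary and the secondary TBS ether, so the primary alcohol should be released selectively at 0 °C.

**Step 14**
Reactants: 21 (4S,5R)-4-[(tert-butyldimethylsilyl)oxy]-5-(hydroxymethyl)dihydrofuran-2(3H)-one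
Product: 22 (2S,3S)-3-[(tert-butyldimethylsilyl)oxy]-5-oxotetrahydrofuran-2-carbaldehyde
Conditions: Dess–Martin periodinane, NaHCO3, CH2Cl2, 0 °C → rt
Reagents that add atoms: none
Why: Dess–Martin oxidation under bicarbonate buffering converts the primary alcohol into the aldehyde under non-basic conditions that should avoid epimerisation of the adjacent oxygenated centre.

**Step 15**
Reactants: 22 (2S,3S)-3-[(tert-butyldimethylsilyl)oxy]-5-oxotetrahydrofuran-2-carbaldehyde
Product: 23 (4S,5R)-4-[(tert-butyldimethylsilyl)oxy]-5-(2-methylprop-1-en-1-yl)dihydrofuran-2(3H)-one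
Conditions: i-PrPPh3I, n-BuLi, THF, 0 °C; then 22, −78 → 0 °C
Reagents that add atoms: isopropyltriphenylphosphonium iodide, CC(C)[P+](c1ccccc1)(c1ccccc1)c1ccccc1.[I-]
Why: Wittig olefination with the non-stabilised isopropylidene ylide at low temperature, where addition to the aldehyde should outrun enolisation and attack on the lactone, installs the 2-methylprop-1-enyl group with no geometrical issue.

**Step 16**
Reactants: 23 (4S,5R)-4-[(tert-butyldimethylsilyl)oxy]-5-(2-methylprop-1-en-1-yl)dihydrofuran-2(3H)-one; 17 (2Z,6E,8S)-8-acetoxy-3,7-dimethyl-10-oxodeca-2,6-dien-1-yl (Z)-2-methylbut-2-enoate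
Product: 25 (2Z,6E,8S)-8-acetoxy-10-hydroxy-10-[(4S,5R)-4-[(tert-butyldimethylsilyl)oxy]-5-(2-methylprop-1-en-1-yl)-2-oxotetrahydrofuran-3-yl]-3,7-dimethyldeca-2,6-dien-1-yl (Z)-2-methylbut-2-enoate (lactone 3,4-trans; both C10 epimers), via lithium enolate 24 (not isolated)
Conditions: 23, LiN(i-Pr)2 (LDA), THF, −78 °C; then 17, −78 °C; aq. NH4Cl
Reagents that add atoms: none
Why: Aldol addition of the preformed lithium enolate of the β-silyloxy lactone at −78 °C, where addition to the aldehyde should be faster than proton transfer or ester attack; the electrophile enters anti to the neighbouring OTBS group, and the configuration of the new C10 carbinol is irrelevant because it is removed in the next step.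

**Step 17**
Reactants: 25 aldol adduct (both C10 epimers)
Product: 27 (2Z,6E,8S,10E)-8-acetoxy-10-[(4S,5R)-4-[(tert-butyldimethylsilyl)oxy]-5-(2-methylprop-1-en-1-yl)-2-oxodihydrofuran-3(2H)-ylidene]-3,7-dimethyldeca-2,6-dien-1-yl (Z)-2-methylbut-2-enoate, via mesylate 26 (not isolated)
Conditions: MsCl, Et3N, CH2Cl2, 0 °C; then DBU, 0 °C → rt
Reagents that add atoms: none
Why: Mesylation followed by E1cB elimination through the lactone enolate should give the conjugated alkylidene lactone as the thermodynamically preferred E isomer, in which the vinylic hydrogen and not the C9 methylene lies syn to the carbonyl group.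

**Step 18**
Reactants: 27 silyl ether of the target
Product: 28 (2Z,6E,8S,10E)-8-acetoxy-10-[(4S,5R)-4-hydroxy-5-(2-methylprop-1-en-1-yl)-2-oxodihydrofuran-3(2H)-ylidene]-3,7-dimethyldeca-2,6-dien-1-yl (Z)-2-methylbut-2-enoate (CNP0201198.1)
Conditions: HF·pyridine, pyridine, THF, 0 °C → rt
Reagents that add atoms: none
Why: Fluoride-mediated cleavage of the secondary TBS ether with buffered HF·pyridine is non-basic and should spare the acetate, the angelate, the lactone and the base-sensitive δ-acetoxy enoate array.

**Compound list**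
1 | (Z)-3-methylpent-2-en-4-yn-1-ol | OC/C=C(/C)C#C | starting material
2 | angelic acid, (Z)-2-methylbut-2-enoic acid | C/C=C(/C)C(=O)O | starting material
3 | (Z)-2-methylbut-2-enoic 2,4,6-trichlorobenzoic anhydride (mixed anhydride, not isolated) | C/C=C(/C)C(=O)OC(=O)c1c(Cl)cc(Cl)cc1Cl | intermediate
4 | (Z)-3-methylpent-2-en-4-yn-1-yl (Z)-2-methylbut-2-enoate | C/C=C(/C)C(=O)OC/C=C(/C)C#C | intermediate
5 | (Z)-3-methylpenta-2,4-dien-1-yl (Z)-2-methylbut-2-enoate | C/C=C(/C)C(=O)OC/C=C(/C)C=C | intermediate
6 | (Z)-3-methyl-5-(4,4,5,5-tetramethyl-1,3,2-dioxaborolan-2-yl)pent-2-en-1-yl (Z)-2-methylbut-2-enoate | C/C=C(/C)C(=O)OC/C=C(/C)CCB1OC(C)(C)C(C)(C)O1 | intermediate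
7 | methyl 3,3-dimethoxypropanoate | COC(=O)CC(OC)OC | starting material
8 | 3,3-dimethoxy-N-methoxy-N-methylpropanamide | CON(C)C(=O)CC(OC)OC | intermediate
9 | 5,5-dimethoxy-1-(trimethylsilyl)pent-1-yn-3-one | COC(CC(=O)C#C[Si](C)(C)C)OC | intermediate
10 | (S)-5,5-dimethoxy-1-(trimethylsilyl)pent-1-yn-3-ol | C[Si](C)(C)C#C[C@@H](O)CC(OC)OC | intermediate
11 | (S)-5,5-dimethoxypent-1-yn-3-ol | C#C[C@@H](O)CC(OC)OC | intermediate
12 | (S)-5-(2,2-dimethoxyethyl)-4-methyl-2,5-dihydro-1,2-oxamagnesole (chelated alkenylmagnesium alkoxide, not isolated) | CC1=C[Mg]O[C@H]1CC(OC)OC | intermediate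
13 | magnesium alkenyl(alkyl)pinacolatoborate from 6 and 12 (ate complex, boron on C6 cis to C8, not isolated) | C/C=C(/C)C(=O)OC/C=C(/C)CC[B-]1(OC(C)(C)C(C)(C)O1)/C=C(/C)[C@H](CC(OC)OC)O[Mg+] | intermediate
14 | 6-boryl-7-iodo adduct after iodination and 1,2-shift (6,7-anti adduct from either alkene face, magnesium alkoxide, not isolated) | C/C=C(/C)C(=O)OC/C=C(/C)CCC(B1OC(C)(C)C(C)(C)O1)C(C)(I)[C@H](CC(OC)OC)O[Mg]Br | intermediate
15 | (2Z,6E,8S)-8-hydroxy-10,10-dimethoxy-3,7-dimethyldeca-2,6-dien-1-yl (Z)-2-methylbut-2-enoate | C/C=C(/C)C(=O)OC/C=C(/C)CC/C=C(\C)[C@@H](O)CC(OC)OC | intermediate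
16 | (2Z,6E,8S)-8-acetoxy-10,10-dimethoxy-3,7-dimethyldeca-2,6-dien-1-yl (Z)-2-methylbut-2-enoate | C/C=C(/C)C(=O)OC/C=C(/C)CC/C=C(\C)[C@H](CC(OC)OC)OC(C)=O | intermediate
17 | (2Z,6E,8S)-8-acetoxy-3,7-dimethyl-10-oxodeca-2,6-dien-1-yl (Z)-2-methylbut-2-enoate | C/C=C(/C)C(=O)OC/C=C(/C)CC/C=C(\C)[C@H](CC=O)OC(C)=O | intermediate
18 | 2-deoxy-D-ribose (drawn as the open-chain aldehyde) | O=CC[C@H](O)[C@H](O)CO | starting material
19 | 2-deoxy-D-ribono-1,4-lactone, (4S,5R)-4-hydroxy-5-(hydroxymethyl)dihydrofuran-2(3H)-one | O=C1C[C@H](O)[C@@H](CO)O1 | intermediate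
20 | (4S,5R)-4-[(tert-butyldimethylsilyl)oxy]-5-{[(tert-butyldimethylsilyl)oxy]methyl}dihydrofuran-2(3H)-one | O=C1C[C@H](O[Si](C)(C)C(C)(C)C)[C@@H](CO[Si](C)(C)C(C)(C)C)O1 | intermediate
21 | (4S,5R)-4-[(tert-butyldimethylsilyl)oxy]-5-(hydroxymethyl)dihydrofuran-2(3H)-one | O=C1C[C@H](O[Si](C)(C)C(C)(C)C)[C@@H](CO)O1 | intermediate
22 | (2S,3S)-3-[(tert-butyldimethylsilyl)oxy]-5-oxotetrahydrofuran-2-carbaldehyde | O=C1C[C@H](O[Si](C)(C)C(C)(C)C)[C@@H](C=O)O1 | intermediate
23 | (4S,5R)-4-[(tert-butyldimethylsilyl)oxy]-5-(2-methylprop-1-en-1-yl)dihydrofuran-2(3H)-one | O=C1C[C@H](O[Si](C)(C)C(C)(C)C)[C@@H](C=C(C)C)O1 | intermediate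
24 | lithium enolate of 23 (not isolated) | [Li]OC1=C[C@H](O[Si](C)(C)C(C)(C)C)[C@@H](C=C(C)C)O1 | intermediate
25 | aldol adduct of 24 and 17 (lactone 3,4-trans, both C10 epimers) | C/C=C(/C)C(=O)OC/C=C(/C)CC/C=C(\C)[C@H](CC(O)[C@@H]1C(=O)O[C@H](C=C(C)C)[C@H]1O[Si](C)(C)C(C)(C)C)OC(C)=O | intermediate
26 | 10-O-methanesulfonate of 25 (not isolated) | C/C=C(/C)C(=O)OC/C=C(/C)CC/C=C(\C)[C@H](CC(OS(C)(=O)=O)[C@@H]1C(=O)O[C@H](C=C(C)C)[C@H]1O[Si](C)(C)C(C)(C)C)OC(C)=O | intermediate
27 | 12-O-tert-butyldimethylsilyl ether of the target | C/C=C(/C)C(=O)OC/C=C(/C)CC/C=C(\C)[C@H](C/C=C1/C(=O)O[C@H](C=C(C)C)[C@H]1O[Si](C)(C)C(C)(C)C)OC(C)=O | intermediate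
28 | CNP0201198.1, (2Z,6E,8S,10E)-8-acetoxy-10-[(4S,5R)-4-hydroxy-5-(2-methylprop-1-en-1-yl)-2-oxodihydrofuran-3(2H)-ylidene]-3,7-dimethyldeca-2,6-dien-1-yl (Z)-2-methylbut-2-enoate | C/C=C(/C)C(=O)OC/C=C(/C)CC/C=C(\C)[C@H](C/C=C1/C(=O)O[C@H](C=C(C)C)[C@H]1O)OC(C)=O | target

**Step count**
Total steps: 18. Longest linear sequence: 10 steps (7 → 28 through steps 4–10 and 16–18).

**Steps most likely to fail**

Step 8 (Proposed new method). What may go wrong is loss of coupling efficiency through incomplete carbomagnesiation or through transfer of a second alkenyl group to boron. Attack of the organomagnesium species on the angelate, or interception of the iodinated intermediate by the neighbouring magnesium alkoxide, could also erode the olefin geometry. The fallback uses known chemistry and sets out from 11 and 5. Zirconium-catalysed syn-methylalumination of 11 (Me3Al, Cp2ZrCl2, CH2Cl2) followed by iodinolysis should give (S,E)-1-iodo-5,5-dimethoxy-2-methylpent-1-en-3-ol F1. Diene 5 is hydroborated at its vinyl terminus with 9-BBN to the B-alkyl-9-BBN derivative F2, which is coupled in the same flask with F1 (Pd(dppf)Cl2, AsPh3, Cs2CO3, DMF/THF/H2O, rt). This B-alkyl Suzuki–Miyaura coupling proceeds with retention of the E geometry and comes back to the route at 15.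

Step 17. What may go wrong is poor E/Z control in the E1cB elimination, or base-induced vinylogous loss of acetic acid from C8 once the alkylidene lactone is formed. The fallback replaces the aldol condensation by an olefination and sets out from 23 (with 17 as partner). Lactone 23 is O-phosphorylated through its enolate (LDA; ClP(O)(OEt)2) to the enol phosphate F3, and a further equivalent of LDA induces the 1,3-phosphoryl shift to the α-(diethoxyphosphoryl) lactone F4. Horner–Wadsworth–Emmons reaction of the sodium salt of F4 (NaH, THF) with aldehyde 17 at low temperature forms the C10=C11 bond directly. The weakly basic stabilised anion should favour the E-alkylidene lactone and avoids mesylate and DBU altogether; the fallback comes back at 27.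

Step 16. What may go wrong is base-induced β-elimination of acetic acid from aldehyde 17, acetyl migration from O8 to the lithium aldolate, or retro-aldol cleavage on warming. The fallback sets out from 23. Trapping of its enolate with Me3SiCl gives the silyl ketene acetal F5, which is added to 17 in a Mukaiyama aldol reaction (BF3·OEt2, CH2Cl2, −78 °C). No basic species or free alkoxide is present, and the fallback comes back at 25.

**Further compounds**
F1 | step 8 | (S,E)-1-iodo-5,5-dimethoxy-2-methylpent-1-en-3-ol | I/C=C(\C)[C@@H](O)CC(OC)OC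
F2 | step 8 | (Z)-5-(9-borabicyclo[3.3.1]nonan-9-yl)-3-methylpent-2-en-1-yl (Z)-2-methylbut-2-enoate | C/C=C(/C)C(=O)OC/C=C(/C)CCB1C2CCCC1CCC2
F3 | step 17 | diethyl (4S,5R)-4-[(tert-butyldimethylsilyl)oxy]-5-(2-methylprop-1-en-1-yl)-4,5-dihydrofuran-2-yl phosphate | CCOP(=O)(OCC)OC1=C[C@H](O[Si](C)(C)C(C)(C)C)[C@@H](C=C(C)C)O1
F4 | step 17 | α-(diethoxyphosphoryl) derivative of lactone 23 (C3 epimers; C4 and C5 as in 23) | CCOP(=O)(OCC)C1C(=O)O[C@H](C=C(C)C)[C@H]1O[Si](C)(C)C(C)(C)C
F5 | step 16 | trimethylsilyl ketene acetal of lactone 23 | C[Si](C)(C)OC1=C[C@H](O[Si](C)(C)C(C)(C)C)[C@@H](C=C(C)C)O1
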